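## Retrosynthetic overview

1. Numbering (used for all intermediates, descriptors included): carbocycle C1–C10, ether O between C5 and C10, C14 on C10, C15 on C4, lactone C11–C13 on C7 closed to O8, ester on O9; ring A is the oxepane with C1–C4, ring B the oxepane with C6–C9.
2. The strategy rests on one feature of ring B: the quaternary ether carbon C10 (methyl C14, CH2 C1, oxygen bridge to C5) lies next to the oxygenated C9, the pattern a ketyl leaves when it adds to a β-alkoxy-β-methylacrylate. The C9–C10 bond is therefore cut to a C9 aldehyde and an (E)-crotonate on O5.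
3. Rings form in the order ring B (SmI2 ketyl closure), ring A (ring-closing metathesis at C2=C3), lactone (oxidation of C12 onto O8); the C13 methylene and the O9 ester come last.
4. The acyclic aldehyde comes from lactone 1: butenolide, anti conjugate allylation (C7), reduction and benzylation, ozonolysis to the C5 aldehyde, (E)-crotylboration (C5 and C4), addition of O5 to ethyl but-2-ynoate, oxidation at C9.
5. C4 is set before any ring exists. An isopropenyl group on C5 with later hydrogenation of a C3=C4 alkene was rejected, because hydrogen should add to the open face of ring A and leave C15 on the side of the C6–C9 bridge, the wrong epimer.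

Key step: step 12

Remark on the chemistry: the facial preference of the Ipc2B crotyl reagent in step 8 is taken from the usual behaviour of the reagent derived from (+)-α-pinene with unbiased aliphatic aldehydes; if it proves opposite, the enantiomeric borane is used.

## Route

Step 1
Reactants: 1 (R)-5-(hydroxymethyl)dihydrofuran-2(3H)-one
Product: 2 (R)-5-[(tert-butyldiphenylsilyloxy)methyl]dihydrofuran-2(3H)-one
Conditions: TBDPSCl, imidazole, DMF, 0 °C to rt
Reagents that add atoms: tert-butyldiphenylsilyl chloride, CC(C)(C)[Si](Cl)(c1ccccc1)c1ccccc1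
Why: Silylation of the primary alcohol; the bulky silyl ether later shields one face of the butenolide and is the one group on O9 that can be removed beside benzyl ethers.

Step 2
Reactants: 2 (R)-5-[(tert-butyldiphenylsilyloxy)methyl]dihydrofuran-2(3H)-one
Product: 4 α-phenylselanyl lactone (C11 epimers), via lithium enolate 3 (not isolated)
Conditions: LiN(i-Pr)2, THF, −78 °C; then PhSeBr, −78 °C
Reagents that add atoms: phenylselenyl bromide, Br[Se]c1ccccc1
Why: α-Selenenylation of the lactone enolate; the new C–Se centre is destroyed in the next step, so its configuration does not matter.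

Step 3
Reactants: 4 α-phenylselanyl lactone
Product: 6 (R)-5-[(tert-butyldiphenylsilyloxy)methyl]furan-2(5H)-one, via selenoxide 5 (not isolated)
Conditions: H2O2 (30% aq.), pyridine, CH2Cl2, 0 °C to rt
Reagents that add atoms: none
Why: Selenoxide syn-elimination can only take a hydrogen from C7 and gives the butenolide without touching the C8 stereocentre.

Step 4
Reactants: 6 (R)-5-[(tert-butyldiphenylsilyloxy)methyl]furan-2(5H)-one
Product: 8 trans-4-allyl lactone (7R,8R), via silyl ketene acetal 7 (not isolated)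
Conditions: CH2=CHCH2MgBr (3 equiv), CuBr·SMe2 (1.5 equiv), Me3SiCl, THF, −78 °C; then aq. NH4Cl
Reagents that add atoms: allylmagnesium bromide, C=CC[Mg]Br
Why: Me3SiCl-accelerated conjugate addition of an allyl cuprate; the allyl group (C6, C5 and one carbon lost later) should enter anti to the CH2OTBDPS group on C8 and so set C7.

Step 5
Reactants: 8 trans-4-allyl lactone
Product: 9 C8,C12-diol (7R,8R)
Conditions: LiBH4, THF, 0 °C to rt
Reagents that add atoms: none
Why: Hydride reduction of the lactone opens it to the 1,4-diol, freeing O8 and giving C12 as CH2OH; no stereocentre is touched and the silyl ether survives.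

Step 6
Reactants: 9 C8,C12-diol
Product: 10 C8,C12-bis(benzyl ether) (7R,8R)
Conditions: BnOC(=NH)CCl3 (3 equiv), TfOH (cat.), CH2Cl2/cyclohexane, 0 °C to rt
Reagents that add atoms: benzyl 2,2,2-trichloroacetimidate, N=C(OCc1ccccc1)C(Cl)(Cl)Cl
Why: Acid-catalysed benzylation with the trichloroacetimidate avoids an alkoxide on O8, which would invite 1,2-migration of the neighbouring silyl group.

Step 7
Reactants: 10 C8,C12-bis(benzyl ether)
Product: 12 C5 aldehyde (7S,8R), via ozonide 11 (not isolated)
Conditions: O3, CH2Cl2, −78 °C; then PPh3, −78 °C to rt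
Reagents that add atoms: ozone, [O-][O+]=O
Why: Ozonolysis with reductive work-up cleaves the terminal alkene to the C5 aldehyde; benzyl and silyl ethers should survive at −78 °C if the ozone stream is stopped at the end point.

Step 8
Reactants: 12 C5 aldehyde; 13 (E)-but-2-ene
Product: 16 anti homoallylic alcohol (4S,5R,7S,8R), via crotylborane 14 (not isolated), via borinate 15 (not isolated)
Conditions: 13, KOt-Bu, n-BuLi, THF, −78 to −45 °C; (−)-Ipc2BOMe, −78 °C; BF3·OEt2; 12, −78 °C; then NaOH, H2O2, 0 °C to rt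
Reagents that add atoms: none
Why: Brown (E)-crotylboration through a chair Zimmerman–Traxler transition state gives the 4,5-anti pair from the E geometry of the crotyl group, and the (−)-Ipc2B reagent (from (+)-α-pinene) should override the weak bias of the β-branched aldehyde and add to the face that makes C5 R and C4 S.

Step 9
Reactants: 16 anti homoallylic alcohol; 17 ethyl but-2-ynoate
Product: 18 (E)-β-alkoxycrotonate on O5 with O9 silylated
Conditions: PMe3 (0.3 equiv), CH2Cl2, 0 °C to rt
Reagents that add atoms: none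
Why: Phosphine-catalysed hetero-Michael addition of the C5 alcohol to the alkynoate should give the thermodynamically preferred (E)-enol ether and brings in C10, C14, C1 and C2.

Step 10
Reactants: 18 (E)-β-alkoxycrotonate on O5 with O9 silylated
Product: 19 C9 primary alcohol
Conditions: Bu4NF, AcOH, THF, 0 °C to rt
Reagents that add atoms: none
Why: Fluoride-mediated desilylation; buffering with AcOH keeps the medium from becoming basic enough to attack the enol ether ester, and the benzyl ethers are inert.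

Step 11
Reactants: 19 C9 primary alcohol
Product: 20 α-benzyloxy aldehyde bearing the O5 (E)-crotonate (4S,5R,7S,8R)
Conditions: Dess–Martin periodinane, NaHCO3, CH2Cl2, 0 °C to rt
Reagents that add atoms: none
Why: Buffered Dess–Martin oxidation is non-basic, so the C8 centre α to the new aldehyde should not epimerise if 20 is used at once.

Step 12
Reactants: 20 α-benzyloxy aldehyde bearing the O5 (E)-crotonate
Product: 21 ring B oxepane hydroxy ester (4S,5R,7S,8R,9S,10R)
Conditions: SmI2 (3 equiv), MeOH (3 equiv), THF, 0 °C to rt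
Reagents that add atoms: none
Why: SmI2 transfers one electron to the C9 aldehyde, the ketyl radical anion adds to C10 of the (E)-β-alkoxycrotonate, a second electron turns the α-ester radical into a samarium enolate and MeOH protonates it; the closest known reaction type is the SmI2-induced reductive cyclisation of aldehydes onto β-alkoxyacrylates and their β-methyl analogues to 2,3-trans cyclic ethers, oxepanes included. Ring B closes 7-exo-trig through the C9–C10 bond, with O5 already in place. C9 is controlled by trivalent samarium bridging the ketyl oxygen and the ester carbonyl, which should place O9 trans to the C1 arm, and the C8 benzyloxy group anti to the ketyl oxygen favours the same face. C10 is controlled by the C5 stereocentre: with the but-3-en-2-yl group pseudo-equatorial and the enol ether turned away from it, the C1 arm should end up syn to the C4 arm and C14 axial. The step needs 2,7-syn-2,3-trans selectivity and closure faster than simple reduction or loss of benzyloxide. The substrate should secure the first because the C5, C7 and C8 substituents, the ketyl oxygen and the ester arm can all be pseudo-equatorial in one twist-chair, and the second because a benzyl ether is a poor leaving group from a ketyl and the acceptor is activated and held close by the metal.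

Step 13
Reactants: 21 ring B oxepane hydroxy ester
Product: 22 O9 tert-butyldimethylsilyl ether of 21
Conditions: TBSOTf, 2,6-lutidine, CH2Cl2, −78 to 0 °C
Reagents that add atoms: tert-butyldimethylsilyl triflate, CC(C)(C)[Si](C)(C)OS(=O)(=O)C(F)(F)F
Why: Silyl triflate silylation reaches the hindered O9 and masks it through reduction, lactone formation and enolate chemistry.

Step 14
Reactants: 22 O9 tert-butyldimethylsilyl ether of 21
Product: 24 C2 aldehyde, via aluminium hemiacetal 23 (not isolated)
Conditions: i-Bu2AlH (1.1 equiv), CH2Cl2, −78 °C; then MeOH, aq. KNaC4H4O6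
Reagents that add atoms: none
Why: Partial reduction of the ester; the tetrahedral aluminium hemiacetal, stabilised by the β-ether oxygen, should persist at −78 °C and release the aldehyde only on work-up.

Step 15
Reactants: 24 C2 aldehyde
Product: 25 oxepane with allyl arm on C10 and but-3-en-2-yl arm on C5
Conditions: Ph3PCH3Br, KOt-Bu, THF, 0 °C; then 24, −78 to 0 °C
Reagents that add atoms: methyltriphenylphosphonium bromide, C[P+](c1ccccc1)(c1ccccc1)c1ccccc1.[Br-]
Why: Wittig methylenation at low temperature should be faster than base-induced β-elimination of the ring oxygen and gives the terminal alkene needed for metathesis.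

Step 16
Reactants: 25 oxepane with allyl arm on C10 and but-3-en-2-yl arm on C5
Product: 26 bicyclic C2=C3 alkene (11-oxabicyclo[4.4.1]undecene)
Conditions: second-generation Grubbs catalyst RuCl2(=CHPh)(H2IMes)(PCy3) (5 mol%), CH2Cl2 (2 mM), 40 °C
Reagents that add atoms: none
Why: Ring-closing metathesis of two monosubstituted alkenes held cis on C5 and C10 of ring B closes ring A as a cis-cycloheptene with loss of ethene; high dilution should suppress oligomers.

Step 17
Reactants: 26 bicyclic C2=C3 alkene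
Product: 27 saturated bicyclic bis(benzyl ether)
Conditions: 2-nitrobenzenesulfonyl hydrazide, Et3N, CH2Cl2, rt
Reagents that add atoms: none
Why: Diimide reduction saturates C2=C3 by concerted syn transfer of two hydrogens, so the double bond cannot first migrate to C3=C4 and scramble C4, as it might on palladium.

Step 18
Reactants: 27 saturated bicyclic bis(benzyl ether)
Product: 28 C8,C12-diol with O9 silylated
Conditions: H2 (1 atm), Pd(OH)2/C, EtOAc/EtOH, rt
Reagents that add atoms: none
Why: Hydrogenolysis of both benzyl ethers frees O8 and the C12 alcohol while the silyl ether on O9 stays.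

Step 19
Reactants: 28 C8,C12-diol with O9 silylated
Product: 31 trans-fused γ-lactone, via hydroxy aldehyde 29 (not isolated), via lactol 30 (not isolated)
Conditions: TEMPO (0.2 equiv), PhI(OAc)2 (2.5 equiv), CH2Cl2, rt
Reagents that add atoms: none
Why: TEMPO/PhI(OAc)2 oxidises the primary C12 alcohol selectively; the aldehyde is trapped by O8 as the five-membered lactol and oxidised on to the lactone, and O9 cannot compete because it is silylated.

Step 20
Reactants: 31 trans-fused γ-lactone
Product: 33 α-(dimethylaminomethyl) lactone (C11 epimers), via lithium enolate 32 (not isolated)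
Conditions: LiN(i-Pr)2, THF, −78 °C; then CH2=NMe2+ I−, −78 °C to rt
Reagents that add atoms: N,N-dimethylmethyleneiminium iodide, C=[N+](C)C.[I-]
Why: Mannich aminomethylation of the lactone enolate introduces C13; the new C11 centre is removed in the next step.

Step 21
Reactants: 33 α-(dimethylaminomethyl) lactone
Product: 35 α-methylene lactone with O9 silylated, via ammonium iodide 34 (not isolated)
Conditions: MeI, MeOH, rt; then NaHCO3 (aq.), CH2Cl2, rt
Reagents that add atoms: none
Why: N-Methylation followed by mild-base β-elimination of trimethylamine unveils the conjugated exocyclic C11=C13 alkene.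

Step 22
Reactants: 35 α-methylene lactone with O9 silylated
Product: 36 C9 alcohol
Conditions: HF·pyridine, THF, 0 °C to rt
Reagents that add atoms: none
Why: Fluoride desilylation under mildly acidic conditions should not add to the α-methylene lactone.

Step 23
Reactants: 36 C9 alcohol; 37 (R)-2-methylbutanoic acid
Product: 38 target CNP0136059.1
Conditions: 2-methyl-6-nitrobenzoic anhydride, Et3N, DMAP, CH2Cl2, rt
Reagents that add atoms: none
Why: Shiina esterification (mixed anhydride, acyl transfer by DMAP) acylates the hindered secondary O9 at room temperature, where the α-stereocentre of the acid should not epimerise.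

## Compound list

1 | (R)-5-(hydroxymethyl)dihydrofuran-2(3H)-one | O=C1CC[C@H](CO)O1 | starting material
2 | (R)-5-[(tert-butyldiphenylsilyloxy)methyl]dihydrofuran-2(3H)-one | O=C1CC[C@H](CO[Si](c2ccccc2)(c2ccccc2)C(C)(C)C)O1 | intermediate
3 | lithium enolate of 2 | [Li]OC1=CC[C@H](CO[Si](c2ccccc2)(c2ccccc2)C(C)(C)C)O1 | intermediate
4 | (5R)-5-[(tert-butyldiphenylsilyloxy)methyl]-3-(phenylselanyl)dihydrofuran-2(3H)-one, both C3 (C11) epimers | O=C1C([Se]c2ccccc2)C[C@H](CO[Si](c2ccccc2)(c2ccccc2)C(C)(C)C)O1 | intermediate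
5 | selenoxide of 4 | O=C1C([Se](=O)c2ccccc2)C[C@H](CO[Si](c2ccccc2)(c2ccccc2)C(C)(C)C)O1 | intermediate
6 | (R)-5-[(tert-butyldiphenylsilyloxy)methyl]furan-2(5H)-one | O=C1C=C[C@H](CO[Si](c2ccccc2)(c2ccccc2)C(C)(C)C)O1 | intermediate
7 | trimethylsilyl ketene acetal of 8 | C[Si](C)(C)OC1=C[C@@H](CC=C)[C@H](CO[Si](c2ccccc2)(c2ccccc2)C(C)(C)C)O1 | intermediate
8 | (4R,5R)-4-allyl-5-[(tert-butyldiphenylsilyloxy)methyl]dihydrofuran-2(3H)-one (trans; 7R,8R) | O=C1C[C@@H](CC=C)[C@H](CO[Si](c2ccccc2)(c2ccccc2)C(C)(C)C)O1 | intermediate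
9 | (2R,3R)-3-allyl-1-(tert-butyldiphenylsilyloxy)pentane-2,5-diol (7R,8R) | C=CC[C@H](CCO)[C@@H](O)CO[Si](c1ccccc1)(c1ccccc1)C(C)(C)C | intermediate
10 | (2R,3R)-2-(benzyloxy)-3-[2-(benzyloxy)ethyl]-1-(tert-butyldiphenylsilyloxy)hex-5-ene (7R,8R) | C=CC[C@H](CCOCc1ccccc1)[C@@H](OCc1ccccc1)CO[Si](c1ccccc1)(c1ccccc1)C(C)(C)C | intermediate
11 | 1,2,4-trioxolane (ozonide) of the terminal alkene of 10 | O1OC(C[C@H](CCOCc2ccccc2)[C@@H](OCc2ccccc2)CO[Si](c2ccccc2)(c2ccccc2)C(C)(C)C)OC1 | intermediate
12 | (3S,4R)-4-(benzyloxy)-3-[2-(benzyloxy)ethyl]-5-(tert-butyldiphenylsilyloxy)pentanal (C5 aldehyde; 7S,8R) | O=CC[C@H](CCOCc1ccccc1)[C@@H](OCc1ccccc1)CO[Si](c1ccccc1)(c1ccccc1)C(C)(C)C | intermediate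
13 | (E)-but-2-ene | C/C=C/C | starting material
14 | (E)-but-2-enylbis(isopinocampheyl)borane from (−)-Ipc2BOMe | C/C=C/CB([C@@H]1C[C@@H]2C[C@H]([C@H]1C)C2(C)C)[C@@H]1C[C@@H]2C[C@H]([C@H]1C)C2(C)C | intermediate
15 | bis(isopinocampheyl)borinate ester of 16 | C=C[C@H](C)[C@H](OB([C@@H]1C[C@@H]2C[C@H]([C@H]1C)C2(C)C)[C@@H]1C[C@@H]2C[C@H]([C@H]1C)C2(C)C)C[C@H](CCOCc1ccccc1)[C@@H](OCc1ccccc1)CO[Si](c1ccccc1)(c1ccccc1)C(C)(C)C | intermediate
16 | (3S,4R,6S,7R)-7-(benzyloxy)-6-[2-(benzyloxy)ethyl]-8-(tert-butyldiphenylsilyloxy)-3-methyloct-1-en-4-ol (anti C4/C5; 4S,5R,7S,8R) | C=C[C@H](C)[C@H](O)C[C@H](CCOCc1ccccc1)[C@@H](OCc1ccccc1)CO[Si](c1ccccc1)(c1ccccc1)C(C)(C)C | intermediate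
17 | ethyl but-2-ynoate | CC#CC(=O)OCC | starting material
18 | ethyl (E)-3-{[(3S,4R,6S,7R)-7-(benzyloxy)-6-[2-(benzyloxy)ethyl]-8-(tert-butyldiphenylsilyloxy)-3-methyloct-1-en-4-yl]oxy}but-2-enoate | C=C[C@H](C)[C@H](O/C(C)=C/C(=O)OCC)C[C@H](CCOCc1ccccc1)[C@@H](OCc1ccccc1)CO[Si](c1ccccc1)(c1ccccc1)C(C)(C)C | intermediate
19 | ethyl (E)-3-{[(3S,4R,6S,7R)-7-(benzyloxy)-6-[2-(benzyloxy)ethyl]-8-hydroxy-3-methyloct-1-en-4-yl]oxy}but-2-enoate | C=C[C@H](C)[C@H](O/C(C)=C/C(=O)OCC)C[C@H](CCOCc1ccccc1)[C@@H](OCc1ccccc1)CO | intermediate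
20 | ethyl (E)-3-{[(3S,4R,6S,7R)-7-(benzyloxy)-6-[2-(benzyloxy)ethyl]-3-methyl-8-oxooct-1-en-4-yl]oxy}but-2-enoate (key-step precursor) | O=C[C@H](OCc1ccccc1)[C@@H](CCOCc2ccccc2)C[C@H]([C@@H](C)C=C)O/C(C)=C/C(=O)OCC | intermediate
21 | ethyl 2-{(2R,3S,4R,5S,7R)-4-(benzyloxy)-5-[2-(benzyloxy)ethyl]-7-[(S)-but-3-en-2-yl]-3-hydroxy-2-methyloxepan-2-yl}acetate (key-step product) | c1ccccc1CO[C@@H]2[C@@H](CCOCc3ccccc3)C[C@H]([C@@H](C)C=C)O[C@](C)(CC(=O)OCC)[C@H]2O | intermediate
22 | O9 tert-butyldimethylsilyl ether of 21 | c1ccccc1CO[C@@H]2[C@@H](CCOCc3ccccc3)C[C@H]([C@@H](C)C=C)O[C@](C)(CC(=O)OCC)[C@H]2O[Si](C)(C)C(C)(C)C | intermediate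
23 | diisobutylaluminium hemiacetal of 22 at C2 | c1ccccc1CO[C@@H]2[C@@H](CCOCc3ccccc3)C[C@H]([C@@H](C)C=C)O[C@](C)(CC(OCC)O[Al](CC(C)C)CC(C)C)[C@H]2O[Si](C)(C)C(C)(C)C | intermediate
24 | C2 aldehyde (2-oxoethyl arm on C10) | c1ccccc1CO[C@@H]2[C@@H](CCOCc3ccccc3)C[C@H]([C@@H](C)C=C)O[C@](C)(CC=O)[C@H]2O[Si](C)(C)C(C)(C)C | intermediate
25 | oxepane with allyl arm on C10 and (S)-but-3-en-2-yl arm on C5 | c1ccccc1CO[C@@H]2[C@@H](CCOCc3ccccc3)C[C@H]([C@@H](C)C=C)O[C@](C)(CC=C)[C@H]2O[Si](C)(C)C(C)(C)C | intermediate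
26 | bicyclic C2=C3 alkene, rings A and B closed (4S,5R,7S,8R,9S,10R) | c1ccccc1CO[C@@H]2[C@@H](CCOCc3ccccc3)C[C@H]4O[C@](C)(C/C=C\[C@@H]4C)[C@H]2O[Si](C)(C)C(C)(C)C | intermediate
27 | saturated bicyclic bis(benzyl ether) | c1ccccc1CO[C@@H]2[C@@H](CCOCc3ccccc3)C[C@H]4O[C@](C)(CCC[C@@H]4C)[C@H]2O[Si](C)(C)C(C)(C)C | intermediate
28 | bicyclic C8,C12-diol with O9 silylated | O[C@@H]2[C@@H](CCO)C[C@H]4O[C@](C)(CCC[C@@H]4C)[C@H]2O[Si](C)(C)C(C)(C)C | intermediate
29 | C12 hydroxy aldehyde | O[C@@H]2[C@@H](CC=O)C[C@H]4O[C@](C)(CCC[C@@H]4C)[C@H]2O[Si](C)(C)C(C)(C)C | intermediate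
30 | C12 lactol (both anomers) | C1C(O)O[C@@H]2[C@@H]1C[C@H]1O[C@](C)(CCC[C@@H]1C)[C@H]2O[Si](C)(C)C(C)(C)C | intermediate
31 | trans-fused γ-lactone with O9 silylated (4S,5R,7R,8R,9S,10R) | C1C(=O)O[C@@H]2[C@@H]1C[C@H]1O[C@](C)(CCC[C@@H]1C)[C@H]2O[Si](C)(C)C(C)(C)C | intermediate
32 | lithium enolate of 31 | C1=C(O[Li])O[C@@H]2[C@@H]1C[C@H]1O[C@](C)(CCC[C@@H]1C)[C@H]2O[Si](C)(C)C(C)(C)C | intermediate
33 | α-(dimethylaminomethyl) lactone, C11 epimers | CN(C)CC1C(=O)O[C@@H]2[C@@H]1C[C@H]1O[C@](C)(CCC[C@@H]1C)[C@H]2O[Si](C)(C)C(C)(C)C | intermediate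
34 | trimethylammonium iodide of 33 | C[N+](C)(C)CC1C(=O)O[C@@H]2[C@@H]1C[C@H]1O[C@](C)(CCC[C@@H]1C)[C@H]2O[Si](C)(C)C(C)(C)C.[I-] | intermediate
35 | α-methylene lactone with O9 silylated | C=C1C(=O)O[C@@H]2[C@@H]1C[C@H]1O[C@](C)(CCC[C@@H]1C)[C@H]2O[Si](C)(C)C(C)(C)C | intermediate
36 | α-methylene lactone C9 alcohol | C=C1C(=O)O[C@@H]2[C@@H]1C[C@H]1O[C@](C)(CCC[C@@H]1C)[C@H]2O | intermediate
37 | (R)-2-methylbutanoic acid | CC[C@@H](C)C(=O)O | starting material
38 | CNP0136059.1, (4S,5R,7R,8R,9S,10R) with (R)-2-methylbutanoate on O9 | C=C1C(=O)O[C@@H]2[C@@H]1C[C@H]1O[C@](C)(CCC[C@@H]1C)[C@H]2OC(=O)[C@H](C)CC | target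

## Step count and risks

Total step count: 23. Longest linear sequence: 23 steps (1 to 38).

Steps most likely to fail:

**Step 12 (ketyl closure of ring B).** Simple reduction of the aldehyde, loss of benzyloxide from the ketyl, or incomplete 2,7-syn-2,3-trans selectivity may outrun or spoil the 7-exo closure onto the β,β-disubstituted acceptor. The fallback closes ring B through the C10–O bond instead, by a methyl-directed 7-endo opening of a C9–C10 epoxide. It sets out from 16 and comes back at 25, by-passing steps 9 to 15. Bu4NF gives the C5,C9-diol F1. TEMPO/PhI(OAc)2 oxidises only the primary alcohol to the hydroxy aldehyde F2. The Ohira–Bestmann reagent (dimethyl (1-diazo-2-oxopropyl)phosphonate, K2CO3, MeOH) gives the terminal alkyne F3. The dianion (n-BuLi, 2 equiv, THF/DMPU) is methylated on carbon with MeI to the methyl alkyne F4. Hydrozirconation with excess Cp2Zr(H)Cl (one equivalent is taken by the free hydroxyl; equilibration should place zirconium on the methyl-bearing C10), then CuCl-catalysed allylation with allyl bromide, gives the (E)-trisubstituted C9=C10 triene F5. Shi epoxidation with the L-fructose-derived ketone (KHSO5, K2CO3, MeCN/dimethoxymethane) should give the (9S,10S)-epoxide F6 and leave the terminal alkenes alone. Camphorsulfonic acid in CH2Cl2 lets O5 open the epoxide at the tertiary C10 with inversion (C9 is deactivated by the C8 benzyloxy group), giving the oxepane alcohol F7. Silylation (TBSOTf, 2,6-lutidine) gives 25.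

**Step 16 (metathesis closure of ring A).** Cross-metathesis to oligomers may win if the two arms on C5 and C10 do not readily turn toward the same face of ring B. The fallback forms the C2=C3 bond by reductive carbonyl coupling. It sets out from 25 and comes back at 26. Ozonolysis (O3, CH2Cl2, −78 °C; PPh3) gives the C2,C3-dialdehyde F8. Slow addition of F8 to TiCl3(DME)1.5 and Zn–Cu in refluxing DME (McMurry coupling on low-valent titanium) gives 26.

**Step 4 (conjugate allylation).** 1,2-Addition of the allyl metal to the lactone carbonyl may compete with 1,4-addition. The fallback brings in C6–C5 as a vinyl group, which adds 1,4 cleanly to this butenolide class, and functionalises its terminus. It sets out from 6 and comes back at 12. CH2=CHMgBr, CuBr·SMe2 and Me3SiCl in THF at −78 °C give the trans-4-vinyl lactone F9. LiBH4 gives the diol F10. Benzyl trichloroacetimidate with catalytic TfOH gives the bis(benzyl ether) F11. Hydroboration with 9-BBN and oxidation (NaOH, H2O2) give the C5 primary alcohol F12. Dess–Martin oxidation gives 12.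

## Further compounds

F1 | step 12 | C5,C9-diol from 16 | C=C[C@H](C)[C@H](O)C[C@H](CCOCc1ccccc1)[C@@H](OCc1ccccc1)CO
F2 | step 12 | C5-hydroxy C9-aldehyde | C=C[C@H](C)[C@H](O)C[C@H](CCOCc1ccccc1)[C@@H](OCc1ccccc1)C=O
F3 | step 12 | terminal alkyne (C9≡C10) | C=C[C@H](C)[C@H](O)C[C@H](CCOCc1ccccc1)[C@@H](OCc1ccccc1)C#C
F4 | step 12 | methyl alkyne (C9≡C10–C14) | C=C[C@H](C)[C@H](O)C[C@H](CCOCc1ccccc1)[C@@H](OCc1ccccc1)C#CC
F5 | step 12 | (E)-C9=C10 triene with allyl arm on C10 | C=C[C@H](C)[C@H](O)C[C@H](CCOCc1ccccc1)[C@@H](OCc1ccccc1)/C=C(\C)CC=C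
F6 | step 12 | (9S,10S)-epoxy alcohol | C=C[C@H](C)[C@H](O)C[C@H](CCOCc1ccccc1)[C@@H](OCc1ccccc1)[C@@H]1O[C@@]1(C)CC=C
F7 | step 12 | oxepane C9 alcohol (desilyl 25) | c1ccccc1CO[C@@H]2[C@@H](CCOCc3ccccc3)C[C@H]([C@@H](C)C=C)O[C@](C)(CC=C)[C@H]2O
F8 | step 16 | C2,C3-dialdehyde from 25 | c1ccccc1CO[C@@H]2[C@@H](CCOCc3ccccc3)C[C@H]([C@@H](C)C=O)O[C@](C)(CC=O)[C@H]2O[Si](C)(C)C(C)(C)C
F9 | step 4 | (4S,5R)-5-[(tert-butyldiphenylsilyloxy)methyl]-4-vinyldihydrofuran-2(3H)-one (trans) | O=C1C[C@@H](C=C)[C@H](CO[Si](c2ccccc2)(c2ccccc2)C(C)(C)C)O1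
F10 | step 4 | vinyl diol | C=C[C@H](CCO)[C@@H](O)CO[Si](c1ccccc1)(c1ccccc1)C(C)(C)C
F11 | step 4 | vinyl bis(benzyl ether) | C=C[C@H](CCOCc1ccccc1)[C@@H](OCc1ccccc1)CO[Si](c1ccccc1)(c1ccccc1)C(C)(C)C
F12 | step 4 | C5 primary alcohol | OCC[C@H](CCOCc1ccccc1)[C@@H](OCc1ccccc1)CO[Si](c1ccccc1)(c1ccccc1)C(C)(C)C
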